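**Remarks on the chemistry.** The target has no stereocentre and no descriptor on the C3–C6'' axis, so the axis is built without stereocontrol. Atom bookkeeping of the folding (chain C6 to C1 equals C4a''–C8a'', unit 1 on C6'') was checked against the target and no structure needed correcting. Compounds 1, 3, 9, 11 and 12 are taken as catalogue materials. Abbreviations: Bn = benzyl; Fl = 5-(benzyloxy)-2-[4-(benzyloxy)phenyl]-7-methoxy-4-oxo-4H-chromen-3-yl (protected unit 1, bonded through C3).

## Structural features

The target is a biflavone: two 2-arylchromen-4-ones joined by one C–C bond between C3 of unit 1 (5-hydroxy-7-methoxy-4'-hydroxyflavone; benzo ring A, pyranone ring C, aryl ring B) and C6'' of unit 2 (luteolin; benzo ring D, pyranone ring F, catechol ring E). There is no stereocentre. The only stereogenic element is the C3–C6'' axis, flanked by four ortho groups (C2 aryl and C4 carbonyl of unit 1, the C5'' and C7'' hydroxyls of unit 2), and it is undefined in the target. Six phenolic hydroxyls must be told apart from the single methyl ether at C7. The catechol of ring E and the phloroglucinol-type rings A and D are easily oxidised or halogenated, and both pyranone rings can be opened by hard nucleophiles at C2 or C2''. The real difficulty is the crowded C3–C6'' bond, which ties the α-carbon of an enone to the carbon lying between two oxygens of ring D, and the need for attachment at C6'' and not C8''. Ring D (C4a'', C5'', C6'', C7'', C8'', C8a'') with O5'', O7'', O1'' and the acyl carbon C4'' is an acylphloroglucinol, the Claisen-folded form of a 3,5,7-trioxo acid chain. The key step uses this: chain carbons C1 to C7 become C8a'', C8'', C7'', C6'', C5'', C4a'' and C4'', so unit 1 only has to sit on the C4 methine of an open chain, and the biaryl bond can be made early as an ordinary bond to a CH2 group.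

## Logic of the disconnections

19 to 18: the four O–CH2Ph bonds are cut. Benzyl ethers keep the future hydroxyls of rings A, B and E inert to base and distinct from the C7 methyl ether. The forward step must remove them without touching the methyl ether or the two C2=C3 bonds and must intercept the benzyl cations.

18 to 16: the O1''–C2'' bond and the C2''=C3'' unsaturation of ring F are removed, leaving the enone and three free hydroxyls on ring D. This reaches the direct product of the folding. The forward step must close through the oxygen para to unit 1 (future O1'') and not through the one between the acyl group and unit 1.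

16 to 14 through 15: the C4a''–C8a'' bond is cut and ring D is unfolded to a tetraketide chain masked as a 4-hydroxy-2-pyranone. The crowded hexasubstituted benzene ring disappears and unit 1 becomes a substituent on pyranone C5. The forward step must fold by Claisen and not aldol chemistry and must spare the chromone of unit 1.

14 to 10 and 13: the bond between the pyranone 6-CH2 group and the ketone carbon (chain C6–C7) is cut. This splits off the whole ring E fragment as an acyl donor and makes the route convergent. The forward step needs a carbanion on the 6-methyl group of 10 and clean 1,2-addition to 13.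

13 to 11 and 12: the alkene is cut. The forward olefination must give the E isomer.

10 to 8 and 9 (8 from 7): pyranone bonds C4–C5 and O1–C2 are cut, removing a three-carbon malonyl unit from the enol of a methyl ketone. The forward step requires the enol of 7 to point toward the carbon that carries unit 1.

7 to 6: the ketone oxygen is removed, leaving a terminal alkene. An allyl group is an acetonyl equivalent that is inert to the acid used to close ring C and cannot form a furan at the diketone stage.

6 to 5 to 4: the O1–C2 bond of ring C is cut, then the bond between the diketone carbon and the allyl CH2. This last cut is the future C3–C6'' bond. The forward allylation must be C-selective and stop at one allyl group.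

4 to 2 and 3, and 2 to 1: the bond between the acetophenone α-carbon and the aroyl carbon is cut, then one O–benzyl bond. Both fragments are catalogue compounds that already carry the C7 methyl ether and the ring B benzyl ether.

## Other disconnections considered

**Alternative 1:** The cut is at C3–C6'' and O1–C2 of ring C, made through an aryl shift. In the forward sense the β,β-diaryl enone A1 would be treated with Tl(NO3)3 (trivalent thallium) in methanol. Methoxythallation of the alkene would be followed by a 1,2-shift of the trioxygenated aryl group from the β- to the α-carbon with loss of monovalent thallium. Acid would then close ring C on the resulting ketal and strip the two methoxymethyl groups to give phenol A2.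

- In its favour: the crowded bond is formed intramolecularly, and ring C and the biaryl arise in one operation.
- Better than the chosen plan on one point: the trioxygenated ring of A2 has two equivalent carbons next to its free hydroxyl, so later annulation of ring F cannot give an 8''-linked isomer.
- Against it: the aryl shift is established for β-monoaryl enones (the isoflavone synthesis) and would have to be extended to a trisubstituted, hindered alkene with two competing β-aryl groups. The migrating ring is doubly ortho-substituted. Trivalent thallium attacks electron-rich trialkoxyarenes and is highly toxic. A1 is itself a hindered enone that is not trivial to assemble.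
- Step economy: ring F (acylation, chain extension, cyclisation) and debenzylation still follow A2, so the count is no lower than in the chosen plan.
- Mechanism: the chosen plan relies on a reaction class with direct precedent, and this one does not.

**Alternative 2:** The cut removes three bonds of ring D (C5''–C6'', C7''–C8'' and C4a''–C5''), so that ring D is built around the biaryl carbon. In the forward sense cyclobutenone A3 and the silyl ynol ether A4 would be heated together. Four-electron opening of A3 gives a vinylketene, which undergoes regioselective (2+2) addition to A4 with the flavonyl-bearing alkyne carbon bonding to the ketene carbonyl carbon. A second ring opening, six-electron closure and tautomerisation would give phenol A5.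

- Equal to the chosen plan: the biaryl carbon is made part of a ring construction, so no hindered cross-coupling is needed.
- Better than the chosen plan: the conditions are neutral and thermal, and the three oxygens of ring D emerge differentiated (free hydroxyl, silyl ether, 4-methoxybenzyl ether). The oxygen para to unit 1 can therefore be unmasked alone and ring F closed without regiochemical doubt.
- Against it: A4 is a silyl ynol ether on a base-sensitive chromone, and its preparation calls for ynolate or acetylide-oxidation chemistry under strong base. Its reacting carbon is flanked by the C2 aryl group and the C4 carbonyl, and conjugation with the enone lowers its nucleophilicity toward the ketene. A3 is a sensitive non-catalogue compound.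
- Step economy: ring F still has to be added to A5 in about four steps, so the route is longer than the chosen plan.
- Mechanism: the pericyclic cascade is well defined but untested with so hindered an alkyne, whereas the chosen Claisen folding places the bulky group on a remote methine.

**Alternative 3:** The cut is C4''–C4a'', preceded by O1''–C2''. In the forward sense phenol A2 would add to the propiolate A6, and saponification would give the β-aryloxycinnamic acid A7. Activation with (CF3CO)2O would then acylate one of the two equivalent ortho carbons of the aryloxy ring and close ring F to the hexabenzyl ether A8. One debenzylation would end the synthesis.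

- Better than the chosen plan: the end game is shorter and more convergent, and symmetry guarantees the 6''-linkage.
- Against it: A2 must first be made, either by the uncertain route of alternative 1 or by a tetra-ortho-substituted cross-coupling, so the central difficulty is displaced and not solved. Only the Z acid can cyclise. The acylation site lies next to a benzyloxy group that is itself pressed by unit 1. The strongly acidic acylating medium can cleave or transfer benzyl groups onto the electron-rich rings.
- Overall: once A2 exists this route is the better one on structure and step economy, but taken from catalogue compounds the chosen plan is the more defensible, because its biaryl bond is an unhindered allylation.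

Key step: step 10

## Route

**Step 1**
Reactants: 1 1-(2,6-dihydroxy-4-methoxyphenyl)ethanone
Product: 2 1-[2-(benzyloxy)-6-hydroxy-4-methoxyphenyl]ethanone
Conditions: BnBr (1.0 equiv), K2CO3 (1.1 equiv), acetone, reflux
Reagents that add atoms: benzyl bromide, BrCc1ccccc1
Why: Williamson etherification; the two hydroxyls of 1 are equivalent, and after the first benzylation the remaining one is locked in a hydrogen bond to the acetyl carbonyl and is far less nucleophilic, so one equivalent of halide should stop at the mono-ether.

**Step 2**
Reactants: 2 1-[2-(benzyloxy)-6-hydroxy-4-methoxyphenyl]ethanone; 3 4-(benzyloxy)benzoyl chloride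
Product: 4 1-[2-(benzyloxy)-6-hydroxy-4-methoxyphenyl]-3-[4-(benzyloxy)phenyl]propane-1,3-dione
Conditions: LiN(SiMe3)2 (3.2 equiv), THF, −78 to −10 °C; then 3, −78 °C to rt; aq. HCl
Reagents that add atoms: none
Why: Direct C-aroylation of the phenoxide–enolate dianion, the one-flask form of the Baker–Venkataraman transposition; the third equivalent of base absorbs the acidic diketone as it forms, and any O-aroyl ester formed first is rearranged to 4 by the same base.

**Step 3**
Reactants: 4 1-[2-(benzyloxy)-6-hydroxy-4-methoxyphenyl]-3-[4-(benzyloxy)phenyl]propane-1,3-dione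
Product: 5 racemic 2-allyl-1-[2-(benzyloxy)-6-hydroxy-4-methoxyphenyl]-3-[4-(benzyloxy)phenyl]propane-1,3-dione
Conditions: allyl methyl carbonate (1.05 equiv), Pd(PPh3)4 (3 mol%), THF, rt
Reagents that add atoms: allyl methyl carbonate, C=CCOC(=O)OC
Why: Tsuji–Trost allylation; the soft diketonate attacks the π-allyl complex of divalent palladium at carbon, O-allylation of the chelated phenol is reversible under zerovalent palladium whereas C-allylation is not, and the less acidic, more hindered mono-allyl product resists a second allylation; this step makes the future C3–C6'' bond.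

**Step 4**
Reactants: 5 racemic 2-allyl-1-[2-(benzyloxy)-6-hydroxy-4-methoxyphenyl]-3-[4-(benzyloxy)phenyl]propane-1,3-dione
Product: 6 3-allyl-5-(benzyloxy)-2-[4-(benzyloxy)phenyl]-7-methoxy-4H-chromen-4-one
Conditions: TsOH·H2O (10 mol%), toluene, 90 °C
Reagents that add atoms: none
Why: Acid-catalysed cyclodehydration of an o-hydroxyaryl 1,3-diketone, the closing stage of the Baker–Venkataraman flavone synthesis; the phenol adds to the aroyl carbonyl and water is lost, the racemic centre of 5 becomes the sp2 carbon C3, and catalytic sulfonic acid leaves the benzyl ethers and the allyl group alone.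

**Step 5**
Reactants: 6 3-allyl-5-(benzyloxy)-2-[4-(benzyloxy)phenyl]-7-methoxy-4H-chromen-4-one
Product: 7 5-(benzyloxy)-2-[4-(benzyloxy)phenyl]-7-methoxy-3-(2-oxopropyl)-4H-chromen-4-one
Conditions: PdCl2 (10 mol%), CuCl (1 equiv), O2 (1 atm), DMF–H2O 7:1, rt
Reagents that add atoms: water, O
Why: Tsuji–Wacker oxidation; Markovnikov hydroxypalladation of the terminal alkene and β-hydride elimination give the methyl ketone, the tetrasubstituted electron-poor C2=C3 bond of the chromone is not a substrate, and CuCl with O2 returns palladium to the divalent state.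

**Step 6**
Reactants: 7 5-(benzyloxy)-2-[4-(benzyloxy)phenyl]-7-methoxy-3-(2-oxopropyl)-4H-chromen-4-one
Product: 8 (Z)-5-(benzyloxy)-2-[4-(benzyloxy)phenyl]-7-methoxy-3-[2-(trimethylsilyloxy)prop-1-enyl]-4H-chromen-4-one
Conditions: Me3SiCl (3 equiv), Et3N (4 equiv), DMF, 80 °C; pentane extraction, cold NaHCO3 wash; used crude
Reagents that add atoms: chlorotrimethylsilane, C[Si](C)(C)Cl
Why: Thermodynamic enol silylation (House conditions); proton exchange through Et3NHCl funnels to the more substituted enol ether, whose trisubstituted double bond is conjugated with C2=C3 of the chromone and arises from the more acidic CH2 group; the Z geometry is expected but plays no role later.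

**Step 7**
Reactants: 8 (Z)-5-(benzyloxy)-2-[4-(benzyloxy)phenyl]-7-methoxy-3-[2-(trimethylsilyloxy)prop-1-enyl]-4H-chromen-4-one; 9 malonyl dichloride
Product: 10 5-Fl-4-hydroxy-6-methyl-2H-pyran-2-one
Conditions: 9 (1.1 equiv), Et2O–CH2Cl2, −78 °C to rt
Reagents that add atoms: none
Why: Effenberger pyranone synthesis; the enol silane is C-acylated by one acid chloride group with loss of Me3SiCl, the new 1,3-dicarbonyl enolises toward the methyl ketone, and that enol oxygen closes on the second acid chloride, placing unit 1 on C5 and the methyl group on C6; low temperature in ether keeps the released HCl from the benzyl ethers.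

**Step 8**
Reactants: 11 3,4-bis(benzyloxy)benzaldehyde; 12 diethyl {2-[methoxy(methyl)amino]-2-oxoethyl}phosphonate
Product: 13 (E)-3-[3,4-bis(benzyloxy)phenyl]-N-methoxy-N-methylprop-2-enamide
Conditions: NaH (1.1 equiv), THF, 0 °C to rt
Reagents that add atoms: none
Why: Horner–Wadsworth–Emmons olefination with a stabilised phosphonate anion; reversible addition and anti-selective elimination give the E alkene.

**Step 9**
Reactants: 10 5-Fl-4-hydroxy-6-methyl-2H-pyran-2-one; 13 (E)-3-[3,4-bis(benzyloxy)phenyl]-N-methoxy-N-methylprop-2-enamide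
Product: 14 6-{(E)-4-[3,4-bis(benzyloxy)phenyl]-2-oxobut-3-enyl}-5-Fl-4-hydroxy-2H-pyran-2-one
Conditions: LiN(iPr)2 (2.2 equiv), THF, −78 to −30 °C; 13 (1.1 equiv), −78 °C; cold aq. HCl
Reagents that add atoms: none
Why: Acylation of a 4-hydroxy-6-methyl-2-pyranone dianion; the second equivalent of amide base deprotonates the 6-methyl group (vinylogous position) and this carbanion adds 1,2 to the Weinreb amide, whose chelated tetrahedral adduct survives until the acid quench so that no acidic ketone meets the dianion; attack of the same carbanion on C2 of the chromone would be a disfavoured 5-endo-trig closure.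

**Step 10**
Reactants: 14 6-{(E)-4-[3,4-bis(benzyloxy)phenyl]-2-oxobut-3-enyl}-5-Fl-4-hydroxy-2H-pyran-2-one
Product: 16 (E)-3-[3,4-bis(benzyloxy)phenyl]-1-(3-Fl-2,4,6-trihydroxyphenyl)prop-2-en-1-one, via magnesium-chelated open-chain trioxo ester 15 (not isolated)
Conditions: Mg(OMe)2 (10 equiv), MeOH–THF, 65 °C; then cold 1 M HCl
Reagents that add atoms: none
Why: Magnesium-bound methoxide adds to the lactone carbonyl (pyranone C2), the ring opens, and the chain is held as the magnesium bis-chelate 15 with enolates spanning O3/O5 and O5/O7. The enolate carbon C6 then attacks the ester carbonyl C1, methoxide is expelled and two enolisations aromatise the new ring, so the bond formed is C4a''–C8a'', with C1, C3 and C5 supplying the oxygens of C8a'', C7'' and C5'' and the C4 methine bringing unit 1 to C6''. The closest known reaction type is the Mg(OMe)2-promoted Claisen cyclisation of 6-(2-oxoalkyl)-4-hydroxy-2-pyranones and of 3,5,7-trioxo esters to acylphloroglucinols, the laboratory counterpart of chalcone synthase. Ring D closes in the 6-(enolexo)-exo-trig mode, the C1 carbonyl lying outside the ring being formed. No stereocentre is created: the C4 methine is flattened on aromatisation, the axis is not controlled and the E alkene is not touched. The selectivity needed is Claisen folding (C6 to C1) over aldol folding (C2 to C7), over Michael closure of C4 onto C9 and over relactonisation; chelation holds C3, C5 and C7 as unreactive enolates and leaves the ester C1 as the only electrophile that C6 can reach through a six-membered transition state, the C7 carbonyl is a deactivated vinylogous ketone, and C4 is a fully substituted, crowded carbanion. The chromone of unit 1 is tetrasubstituted at C2=C3 and flanked by aryl groups, so reversible methoxide addition there should not compete, and benzyl and methyl ethers are inert. Cold dilute acid releases the product from its magnesium phenolate; closure to the flavanone isomer on standing is tolerated because the next step accepts both forms.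

**Step 11**
Reactants: 16 (E)-3-[3,4-bis(benzyloxy)phenyl]-1-(3-Fl-2,4,6-trihydroxyphenyl)prop-2-en-1-one
Product: 18 2-[3,4-bis(benzyloxy)phenyl]-6-Fl-5,7-dihydroxy-4H-chromen-4-one, via racemic flavanone 17 (not isolated)
Conditions: I2 (10 mol%), DMSO, 120 °C
Reagents that add atoms: none
Why: Iodine-mediated oxidative cyclisation of a 2'-hydroxychalcone; 6-endo-trig oxa-Michael closure gives flavanone 17, α-iodination and loss of HI give the flavone, and DMSO turns HI back into I2. The hydroxyl between the acyl group and unit 1 is buttressed into the hydrogen bond with the ketone, which turns the enone toward the other ortho hydroxyl (next to C8''–H, para to unit 1) whose proton is freely accessible to base, so closure through that oxygen and hence the 6''-linkage is expected; catalytic iodine limits ring iodination.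

**Step 12**
Reactants: 18 2-[3,4-bis(benzyloxy)phenyl]-6-Fl-5,7-dihydroxy-4H-chromen-4-one
Product: 19 2-(3,4-dihydroxyphenyl)-5,7-dihydroxy-6-[5-hydroxy-2-(4-hydroxyphenyl)-7-methoxy-4-oxo-4H-chromen-3-yl]-4H-chromen-4-one
Conditions: BCl3 (8 equiv), C6HMe5 (10 equiv), CH2Cl2, −78 °C; MeOH quench
Reagents that add atoms: none
Why: Lewis-acid debenzylation with a non-basic cation scavenger; BCl3 ionises each benzyl ether and pentamethylbenzene captures the benzyl cation by Friedel–Crafts alkylation before it can re-alkylate the electron-rich rings, while at −78 °C the C7 methyl ether (not peri to a carbonyl) and both C2=C3 bonds are untouched.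

## Compound list

1 | 1-(2,6-dihydroxy-4-methoxyphenyl)ethanone | CC(=O)c1c(O)cc(OC)cc1O | starting material
2 | 1-[2-(benzyloxy)-6-hydroxy-4-methoxyphenyl]ethanone | CC(=O)c1c(O)cc(OC)cc1OCc1ccccc1 | intermediate
3 | 4-(benzyloxy)benzoyl chloride | O=C(Cl)c1ccc(OCc2ccccc2)cc1 | starting material
4 | 1-[2-(benzyloxy)-6-hydroxy-4-methoxyphenyl]-3-[4-(benzyloxy)phenyl]propane-1,3-dione | COc1cc(O)c(C(=O)CC(=O)c2ccc(OCc3ccccc3)cc2)c(OCc2ccccc2)c1 | intermediate
5 | racemic 2-allyl-1-[2-(benzyloxy)-6-hydroxy-4-methoxyphenyl]-3-[4-(benzyloxy)phenyl]propane-1,3-dione | COc1cc(O)c(C(=O)C(CC=C)C(=O)c2ccc(OCc3ccccc3)cc2)c(OCc2ccccc2)c1 | intermediate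
6 | 3-allyl-5-(benzyloxy)-2-[4-(benzyloxy)phenyl]-7-methoxy-4H-chromen-4-one | COc1cc(OCc2ccccc2)c2c(=O)c(CC=C)c(-c3ccc(OCc4ccccc4)cc3)oc2c1 | intermediate
7 | 5-(benzyloxy)-2-[4-(benzyloxy)phenyl]-7-methoxy-3-(2-oxopropyl)-4H-chromen-4-one | COc1cc(OCc2ccccc2)c2c(=O)c(CC(C)=O)c(-c3ccc(OCc4ccccc4)cc3)oc2c1 | intermediate
8 | (Z)-5-(benzyloxy)-2-[4-(benzyloxy)phenyl]-7-methoxy-3-[2-(trimethylsilyloxy)prop-1-enyl]-4H-chromen-4-one | COc1cc(OCc2ccccc2)c2c(=O)c(/C=C(/C)O[Si](C)(C)C)c(-c3ccc(OCc4ccccc4)cc3)oc2c1 | intermediate
9 | malonyl dichloride | O=C(Cl)CC(=O)Cl | starting material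
10 | 5-Fl-4-hydroxy-6-methyl-2H-pyran-2-one | COc1cc(OCc2ccccc2)c2c(=O)c(-c3c(O)cc(=O)oc3C)c(-c3ccc(OCc4ccccc4)cc3)oc2c1 | intermediate
11 | 3,4-bis(benzyloxy)benzaldehyde | O=Cc1ccc(OCc2ccccc2)c(OCc2ccccc2)c1 | starting material
12 | diethyl {2-[methoxy(methyl)amino]-2-oxoethyl}phosphonate | CCOP(=O)(CC(=O)N(C)OC)OCC | starting material
13 | (E)-3-[3,4-bis(benzyloxy)phenyl]-N-methoxy-N-methylprop-2-enamide | CON(C)C(=O)/C=C/c1ccc(OCc2ccccc2)c(OCc2ccccc2)c1 | intermediate
14 | 6-{(E)-4-[3,4-bis(benzyloxy)phenyl]-2-oxobut-3-enyl}-5-Fl-4-hydroxy-2H-pyran-2-one | COc1cc(OCc2ccccc2)c2c(=O)c(-c3c(O)cc(=O)oc3CC(=O)/C=C/c3ccc(OCc4ccccc4)c(OCc4ccccc4)c3)c(-c3ccc(OCc4ccccc4)cc3)oc2c1 | intermediate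
15 | methyl (E)-9-[3,4-bis(benzyloxy)phenyl]-4-Fl-3,5,7-trioxonon-8-enoate, present as its magnesium chelate and drawn as the neutral triketo ester (the C4 centre is lost on enolisation) | COC(=O)CC(=O)C(C(=O)CC(=O)/C=C/c1ccc(OCc2ccccc2)c(OCc2ccccc2)c1)c1c(-c2ccc(OCc3ccccc3)cc2)oc2cc(OC)cc(OCc3ccccc3)c2c1=O | intermediate
16 | (E)-3-[3,4-bis(benzyloxy)phenyl]-1-(3-Fl-2,4,6-trihydroxyphenyl)prop-2-en-1-one | COc1cc(OCc2ccccc2)c2c(=O)c(-c3c(O)cc(O)c(C(=O)/C=C/c4ccc(OCc5ccccc5)c(OCc5ccccc5)c4)c3O)c(-c3ccc(OCc4ccccc4)cc3)oc2c1 | intermediate
17 | racemic 2-[3,4-bis(benzyloxy)phenyl]-6-Fl-5,7-dihydroxychroman-4-one | COc1cc(OCc2ccccc2)c2c(=O)c(-c3c(O)cc4c(c3O)C(=O)CC(c3ccc(OCc5ccccc5)c(OCc5ccccc5)c3)O4)c(-c3ccc(OCc4ccccc4)cc3)oc2c1 | intermediate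
18 | 2-[3,4-bis(benzyloxy)phenyl]-6-Fl-5,7-dihydroxy-4H-chromen-4-one | COc1cc(OCc2ccccc2)c2c(=O)c(-c3c(O)cc4oc(-c5ccc(OCc6ccccc6)c(OCc6ccccc6)c5)cc(=O)c4c3O)c(-c3ccc(OCc4ccccc4)cc3)oc2c1 | intermediate
19 | 2-(3,4-dihydroxyphenyl)-5,7-dihydroxy-6-[5-hydroxy-2-(4-hydroxyphenyl)-7-methoxy-4-oxo-4H-chromen-3-yl]-4H-chromen-4-one | COc1cc(O)c2c(=O)c(-c3c(O)cc4oc(-c5ccc(O)c(O)c5)cc(=O)c4c3O)c(-c3ccc(O)cc3)oc2c1 | target

## Step count and least certain steps

Total: 12 steps. Longest linear sequence: 11 steps (steps 1 to 7 and 9 to 12); step 8 is a one-step side branch.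

**Step 10 (key step).**
- What may go wrong: the lactone anion may resist methanolysis, so that forcing conditions are needed. Under these the enone can take up methoxide, the chain can fold by aldol addition of C2 to C7 or by Michael closure of C4 onto C9, or the 2-substituted 1,3-diketone can fragment by retro-Claisen attack. The cause would be a C4 substituent that is much larger than in the known cases and could distort the chelate.
- Fallback (sets out from 10, returns at 16): the dianion of 10 would be acylated with N-methoxy-N-methylacetamide to 5-Fl-4-hydroxy-6-(2-oxopropyl)-2H-pyran-2-one F1. F1 has no enone and can be pushed harder; it would be folded with Mg(OMe)2 in methanol to 1-(3-Fl-2,4,6-trihydroxyphenyl)ethanone F2. Claisen–Schmidt condensation of F2 with 11 (KOH, ethanol) would then build the alkene after ring D exists and give 16.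

**Step 11.**
- What may go wrong: partial ring closure through the hydroxyl between the acyl group and unit 1, leading to the 8''-linked series, because an intramolecular attack feels the neighbouring unit 1 less than an intermolecular reagent would. Iodination of ring D at C8'' is a lesser risk.
- Fallback (sets out from 16, returns at 19): this uses the strong steric bias of intermolecular O-alkylation. MeOCH2Cl (2.2 equiv) with iPr2NEt would cap the two accessible hydroxyls and give the 4',6'-bis(methoxymethyl) ether F3, leaving only the chelated, doubly flanked hydroxyl. BnBr with Cs2CO3 in DMF would benzylate that oxygen to give F4, reversible flavanone closure being drained by the alkylation. HCl in methanol would remove both acetals to give the 2'-benzyl ether F5, in which only the correct oxygen can cyclise. I2 in DMSO would give the 5''-O-benzyl flavone F6, and BCl3 with pentamethylbenzene would give 19.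

**Step 6 (with its consequence in step 7).**
- What may go wrong: enolisation toward the methyl group instead of the crowded CH2 group, because allylic strain with the C2 aryl group and the C4 carbonyl may cancel the conjugative preference. Step 7 would then build a pyranone with unit 1 on a 6-CH2 group. Slow C-acylation at the hindered carbon is a second risk.
- Fallback (sets out from 6, returns at 10): the regiochemistry is fixed by construction.
  - Lemieux–Johnson cleavage of 6 (OsO4 cat., NaIO4, 2,6-lutidine, dioxane–water) would give the aldehyde Fl–CH2–CHO F7.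
  - Roskamp homologation with ethyl diazoacetate and SnCl2 would give ethyl 4-Fl-3-oxobutanoate F8.
  - The dianion of F8 (LiN(iPr)2, 2.2 equiv) would be acetylated at its γ-carbon with N-methoxy-N-methylacetamide to ethyl 4-Fl-3,5-dioxohexanoate F9.
  - Lactonisation with 1,8-diazabicyclo[5.4.0]undec-7-ene in hot toluene would give 10.

**Step 9.**
- What may go wrong: conjugate addition of the delocalised carbanion to the cinnamoyl system, premature collapse of the tetrahedral adduct followed by proton transfer that stops the reaction at partial conversion, or base-induced fragmentation of the N-methoxy amide.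
- Fallback (sets out from 13 and 10, returns at 14): 13 would be reduced with iBu2AlH at −78 °C to (E)-3-[3,4-bis(benzyloxy)phenyl]prop-2-enal F10. Aldol addition of the dianion of 10 to F10 would give the racemic allylic alcohol 5-Fl-4-hydroxy-6-{(E)-4-[3,4-bis(benzyloxy)phenyl]-2-hydroxybut-3-enyl}-2H-pyran-2-one F11. Oxidation of the allylic alcohol with MnO2 in CH2Cl2 would give 14.

## Further compounds

F1 | step 10 | 5-Fl-4-hydroxy-6-(2-oxopropyl)-2H-pyran-2-one | COc1cc(OCc2ccccc2)c2c(=O)c(-c3c(O)cc(=O)oc3CC(C)=O)c(-c3ccc(OCc4ccccc4)cc3)oc2c1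
F2 | step 10 | 1-(3-Fl-2,4,6-trihydroxyphenyl)ethanone | COc1cc(OCc2ccccc2)c2c(=O)c(-c3c(O)cc(O)c(C(C)=O)c3O)c(-c3ccc(OCc4ccccc4)cc3)oc2c1
F3 | step 11 | (E)-3-[3,4-bis(benzyloxy)phenyl]-1-[3-Fl-2-hydroxy-4,6-bis(methoxymethoxy)phenyl]prop-2-en-1-one | COc1cc(OCc2ccccc2)c2c(=O)c(-c3c(OCOC)cc(OCOC)c(C(=O)/C=C/c4ccc(OCc5ccccc5)c(OCc5ccccc5)c4)c3O)c(-c3ccc(OCc4ccccc4)cc3)oc2c1
F4 | step 11 | (E)-1-[2-(benzyloxy)-3-Fl-4,6-bis(methoxymethoxy)phenyl]-3-[3,4-bis(benzyloxy)phenyl]prop-2-en-1-one | COc1cc(OCc2ccccc2)c2c(=O)c(-c3c(OCOC)cc(OCOC)c(C(=O)/C=C/c4ccc(OCc5ccccc5)c(OCc5ccccc5)c4)c3OCc3ccccc3)c(-c3ccc(OCc4ccccc4)cc3)oc2c1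
F5 | step 11 | (E)-1-[2-(benzyloxy)-3-Fl-4,6-dihydroxyphenyl]-3-[3,4-bis(benzyloxy)phenyl]prop-2-en-1-one | COc1cc(OCc2ccccc2)c2c(=O)c(-c3c(O)cc(O)c(C(=O)/C=C/c4ccc(OCc5ccccc5)c(OCc5ccccc5)c4)c3OCc3ccccc3)c(-c3ccc(OCc4ccccc4)cc3)oc2c1
F6 | step 11 | 5-(benzyloxy)-2-[3,4-bis(benzyloxy)phenyl]-6-Fl-7-hydroxy-4H-chromen-4-one | COc1cc(OCc2ccccc2)c2c(=O)c(-c3c(O)cc4oc(-c5ccc(OCc6ccccc6)c(OCc6ccccc6)c5)cc(=O)c4c3OCc3ccccc3)c(-c3ccc(OCc4ccccc4)cc3)oc2c1
F7 | step 6 | 2-Fl-acetaldehyde | COc1cc(OCc2ccccc2)c2c(=O)c(CC=O)c(-c3ccc(OCc4ccccc4)cc3)oc2c1
F8 | step 6 | ethyl 4-Fl-3-oxobutanoate | CCOC(=O)CC(=O)Cc1c(-c2ccc(OCc3ccccc3)cc2)oc2cc(OC)cc(OCc3ccccc3)c2c1=O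
F9 | step 6 | ethyl 4-Fl-3,5-dioxohexanoate (racemic, enolisable) | CCOC(=O)CC(=O)C(C(C)=O)c1c(-c2ccc(OCc3ccccc3)cc2)oc2cc(OC)cc(OCc3ccccc3)c2c1=O
F10 | step 9 | (E)-3-[3,4-bis(benzyloxy)phenyl]prop-2-enal | O=C/C=C/c1ccc(OCc2ccccc2)c(OCc2ccccc2)c1
F11 | step 9 | racemic 5-Fl-4-hydroxy-6-{(E)-4-[3,4-bis(benzyloxy)phenyl]-2-hydroxybut-3-enyl}-2H-pyran-2-one | COc1cc(OCc2ccccc2)c2c(=O)c(-c3c(O)cc(=O)oc3CC(O)/C=C/c3ccc(OCc4ccccc4)c(OCc4ccccc4)c3)c(-c3ccc(OCc4ccccc4)cc3)oc2c1
A1 | alternative 1 | 1-[2-(benzyloxy)-4-methoxy-6-(methoxymethoxy)phenyl]-3-[2,6-bis(benzyloxy)-4-(methoxymethoxy)phenyl]-3-[4-(benzyloxy)phenyl]prop-2-en-1-one (either alkene geometry) | COCOc1cc(OC)cc(OCc2ccccc2)c1C(=O)C=C(c1ccc(OCc2ccccc2)cc1)c1c(OCc2ccccc2)cc(OCOC)cc1OCc1ccccc1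
A2 | alternative 1 | 5-(benzyloxy)-3-[2,6-bis(benzyloxy)-4-hydroxyphenyl]-2-[4-(benzyloxy)phenyl]-7-methoxy-4H-chromen-4-one | COc1cc(OCc2ccccc2)c2c(=O)c(-c3c(OCc4ccccc4)cc(O)cc3OCc3ccccc3)c(-c3ccc(OCc4ccccc4)cc3)oc2c1
A3 | alternative 2 | 3-[(4-methoxybenzyl)oxy]cyclobut-2-en-1-one | O=C1CC(OCc2ccc(OC)cc2)=C1
A4 | alternative 2 | 5-(benzyloxy)-2-[4-(benzyloxy)phenyl]-7-methoxy-3-{[tri(propan-2-yl)silyloxy]ethynyl}-4H-chromen-4-one | COc1cc(OCc2ccccc2)c2c(=O)c(C#CO[Si](C(C)C)(C(C)C)C(C)C)c(-c3ccc(OCc4ccccc4)cc3)oc2c1
A5 | alternative 2 | 5-(benzyloxy)-2-[4-(benzyloxy)phenyl]-3-{2-hydroxy-4-[(4-methoxybenzyl)oxy]-6-[tri(propan-2-yl)silyloxy]phenyl}-7-methoxy-4H-chromen-4-one | COc1cc(OCc2ccccc2)c2c(=O)c(-c3c(O)cc(OCc4ccc(OC)cc4)cc3O[Si](C(C)C)(C(C)C)C(C)C)c(-c3ccc(OCc4ccccc4)cc3)oc2c1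
A6 | alternative 3 | methyl 3-[3,4-bis(benzyloxy)phenyl]prop-2-ynoate | COC(=O)C#Cc1ccc(OCc2ccccc2)c(OCc2ccccc2)c1
A7 | alternative 3 | (Z)-3-[3,4-bis(benzyloxy)phenyl]-3-[3,5-bis(benzyloxy)-4-Fl-phenoxy]prop-2-enoic acid | OC(=O)/C=C(\Oc1cc(OCc2ccccc2)c(-c2c(-c3ccc(OCc4ccccc4)cc3)oc3cc(OC)cc(OCc4ccccc4)c3c2=O)c(OCc2ccccc2)c1)c1ccc(OCc2ccccc2)c(OCc2ccccc2)c1
A8 | alternative 3 | 5,7-bis(benzyloxy)-2-[3,4-bis(benzyloxy)phenyl]-6-Fl-4H-chromen-4-one (hexabenzyl ether of the target) | COc1cc(OCc2ccccc2)c2c(=O)c(-c3c(OCc4ccccc4)cc4oc(-c5ccc(OCc6ccccc6)c(OCc6ccccc6)c5)cc(=O)c4c3OCc3ccccc3)c(-c3ccc(OCc4ccccc4)cc3)oc2c1
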